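**Retrosynthetic overview**

1. The target depside is traced back, through hydrogenolysis of a benzyl ester (ring B CO2H) and a benzyl ether (ring A C4–OH) and O-methylation at ring A C2, to a benzyl-protected depside whose ring A is a 2,4-dihydroxy-6-pentylbenzoate.
2. Key disconnection: the ring A C1–C6 bond (carbonyl-bearing carbon to pentyl-bearing carbon). Ring A atoms C1–C6 are C2–C7 of a 3,5,7-trioxododecanoyl chain, the ring A C2 and C4 oxygens are the chain C3 and C5 ketone oxygens, the pentyl group is chain C8–C12, and the depside carbonyl is chain C1, already esterified to the ring B C4 oxygen.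
3. The triketo aryl ester is cut at the ring B O–C1 bond into the ring B phenol and an acylketene, released by thermolysis of a diketo-dioxinone built from 2,2,6-trimethyl-1,3-dioxin-4-one by two C-acylations (acetyl chloride, then the Weinreb amide of hexanoic acid).
4. The ring B phenol comes from olivetol: Vilsmeier formylation, 4-O-allylation, 2-O-methylation, Pinnick oxidation, benzyl ester formation, deallylation.
5. Ring order: ring B is carried through from olivetol; ring A is the only ring formed, by aldol aromatization in step 11.

Key step: step 11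

Remark on the chemistry: the target has no stereocentre. Ring A is the acyl ring and ring B the ring carrying the free carboxyl group, and locants in each ring start at its carbonyl-bearing carbon. The triketo ester and its aldol adduct are drawn as single tautomers although they should exist as enol mixtures; the adduct is racemic at its carbinol carbon, which is lost on dehydration.

**Route**

Step 1
Reactants: 1 olivetol (5-pentylbenzene-1,3-diol)
Product: 3 2,4-dihydroxy-6-pentylbenzaldehyde, via iminium chloride 2 (not isolated)
Conditions: POCl3, DMF, 0 °C to rt; then H2O, 50 °C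
Reagents that add atoms: N,N-dimethylformamide CN(C)C=O; water O
Why: Vilsmeier–Haack formylation of a 5-alkylresorcinol should occur at C4 (para to one hydroxyl, ortho to the other) rather than at the doubly flanked C2, and the iminium salt 2 is hydrolysed on aqueous work-up.

Step 2
Reactants: 3 2,4-dihydroxy-6-pentylbenzaldehyde
Product: 4 4-(allyloxy)-2-hydroxy-6-pentylbenzaldehyde
Conditions: allyl bromide (1.05 equiv), K2CO3, acetone, rt
Reagents that add atoms: allyl bromide C=CCBr
Why: Williamson etherification with one equivalent of halide should go at the C4 hydroxyl, which is para to the formyl group, more acidic and free, while the C2 hydroxyl is held in a hydrogen bond to the aldehyde.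

Step 3
Reactants: 4 4-(allyloxy)-2-hydroxy-6-pentylbenzaldehyde
Product: 5 4-(allyloxy)-2-methoxy-6-pentylbenzaldehyde
Conditions: MeI, K2CO3, DMF, 40 °C
Reagents that add atoms: iodomethane CI
Why: Williamson methylation of the remaining chelated phenol should proceed under these more forcing conditions (polar solvent, excess halide).

Step 4
Reactants: 5 4-(allyloxy)-2-methoxy-6-pentylbenzaldehyde
Product: 6 4-(allyloxy)-2-methoxy-6-pentylbenzoic acid
Conditions: NaClO2, NaH2PO4, 2-methylbut-2-ene, t-BuOH/H2O, rt
Reagents that add atoms: sodium chlorite [Na+].[O-]Cl=O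
Why: Pinnick oxidation converts hindered aryl aldehydes to acids under buffered conditions, and the excess trisubstituted alkene scavenges HOCl so that the allyl ether and the electron-rich ring should not be chlorinated.

Step 5
Reactants: 6 4-(allyloxy)-2-methoxy-6-pentylbenzoic acid
Product: 7 benzyl 4-(allyloxy)-2-methoxy-6-pentylbenzoate
Conditions: BnBr, K2CO3, DMF, rt
Reagents that add atoms: benzyl bromide BrCc1ccccc1
Why: O-alkylation of the carboxylate (SN2 at the benzylic halide) is indifferent to the two ortho substituents that would hinder an esterification by attack at the carbonyl.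

Step 6
Reactants: 7 benzyl 4-(allyloxy)-2-methoxy-6-pentylbenzoate
Product: 8 benzyl 4-hydroxy-2-methoxy-6-pentylbenzoate
Conditions: Pd(PPh3)4 (5 mol %), morpholine, THF, rt
Reagents that add atoms: none
Why: Tsuji–Trost deallylation, in which zerovalent palladium ionises the aryl allyl ether to a π-allyl complex that morpholine captures, should free the ring B C4 phenol without touching the benzyl ester.

Step 7
Reactants: 9 2,2,6-trimethyl-4H-1,3-dioxin-4-one
Product: 11 2,2-dimethyl-6-(2-oxopropyl)-4H-1,3-dioxin-4-one, via lithium dienolate 10 (not isolated)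
Conditions: LiN(SiMe3)2, THF, −78 °C; then AcCl (0.5 equiv), −78 °C; aq. NH4Cl
Reagents that add atoms: acetyl chloride CC(=O)Cl
Why: γ-Deprotonation gives the vinylogous ester dienolate 10, which undergoes crossed Claisen C-acylation at its exocyclic carbon; a second equivalent of 10 takes up the acidic proton of 11 and is recovered as 9.

Step 8
Reactants: 12 hexanoyl chloride
Product: 13 N-methoxy-N-methylhexanamide
Conditions: MeNH(OMe)·HCl, K2CO3, EtOAc/H2O, 0 °C to rt
Reagents that add atoms: N,O-dimethylhydroxylamine hydrochloride CNOC.Cl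
Why: Schotten–Baumann acylation of the hydroxylamine under biphasic conditions is a standard preparation of Weinreb amides.

Step 9
Reactants: 11 2,2-dimethyl-6-(2-oxopropyl)-4H-1,3-dioxin-4-one; 13 N-methoxy-N-methylhexanamide
Product: 15 6-(2,4-dioxononyl)-2,2-dimethyl-4H-1,3-dioxin-4-one, via dilithium dienediolate 14 (not isolated)
Conditions: LiN(iPr)2 (2.2 equiv), THF, −78 °C; then 13, −78 to −40 °C; 1 M HCl
Reagents that add atoms: none
Why: Dianion Claisen condensation, in which the second deprotonation occurs at the terminal methyl group and this more reactive carbanion site of 14 attacks the Weinreb amide, whose chelated tetrahedral intermediate prevents over-addition until the acidic quench.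

Step 10
Reactants: 15 6-(2,4-dioxononyl)-2,2-dimethyl-4H-1,3-dioxin-4-one; 8 benzyl 4-hydroxy-2-methoxy-6-pentylbenzoate
Product: 17 benzyl 2-methoxy-6-pentyl-4-(3,5,7-trioxododecanoyloxy)benzoate, via acylketene 16 (not isolated)
Conditions: 15 (1.3 equiv) added slowly to 8 in toluene, 110 °C; concentrated and used crude
Reagents that add atoms: none
Why: Retro-hetero-Diels–Alder loss of acetone from the dioxinone gives acylketene 16, which the ring B phenol (both ortho positions are CH) captures to give the aryl β-keto ester, so the depside ester bond is made without activating any 2,6-disubstituted benzoic acid.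

Step 11
Reactants: 17 benzyl 2-methoxy-6-pentyl-4-(3,5,7-trioxododecanoyloxy)benzoate
Product: 19 benzyl 4-(2,4-dihydroxy-6-pentylbenzoyloxy)-2-methoxy-6-pentylbenzoate, via aldol adduct 18 (not isolated)
Conditions: Et3N (0.5 equiv), CH2Cl2, 0 °C to rt; then CF3CO2H, rt
Reagents that add atoms: none
Why: Et3N reversibly deprotonates the strongly enolized triketo ester, and the enolate that is nucleophilic at chain C2 (between the aryl ester carbonyl and the C3 ketone) adds to the C7 ketone to give aldol 18, whose tertiary carbinol is then lost under acid while the two remaining ring carbonyls enolize to the aromatic resorcylate. The closest known reaction type is the base-mediated aldol cycloaromatization of 3,5,7-triketo esters obtained by trapping dioxinone-derived acylketenes, the biomimetic counterpart of orsellinate-type polyketide folding. Ring A closes in the 6-(enolexo)-exo-trig mode, forming its C1–C6 bond (chain C2–C7). No stereocentre persists, since the carbinol carbon of 18 is racemic and is destroyed on dehydration. The step needs C2-to-C7 aldol closure in preference to Claisen attack of C6 on C1 or lactonization of the C5 enol oxygen onto C1, both of which would expel the ring B phenoxide. This should be secured by the higher electrophilicity of the C7 ketone relative to the ester carbonyl, by a weak non-nucleophilic amine in an aprotic solvent with no alkoxide present, and by the fact that the more acidic C4 and C6 methylenes have only reversible or four-membered options under these conditions while the aldol is drained irreversibly by aromatization.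

Step 12
Reactants: 19 benzyl 4-(2,4-dihydroxy-6-pentylbenzoyloxy)-2-methoxy-6-pentylbenzoate
Product: 20 benzyl 4-[4-(benzyloxy)-2-hydroxy-6-pentylbenzoyloxy]-2-methoxy-6-pentylbenzoate
Conditions: BnBr (1.05 equiv), K2CO3, acetone, rt
Reagents that add atoms: benzyl bromide BrCc1ccccc1
Why: Williamson benzylation should select the ring A C4 hydroxyl, since the C2 hydroxyl is hydrogen-bonded to the depside carbonyl and less acidic.

Step 13
Reactants: 20 benzyl 4-[4-(benzyloxy)-2-hydroxy-6-pentylbenzoyloxy]-2-methoxy-6-pentylbenzoate
Product: 21 benzyl 4-[4-(benzyloxy)-2-methoxy-6-pentylbenzoyloxy]-2-methoxy-6-pentylbenzoate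
Conditions: MeI, K2CO3, DMF, rt to 40 °C
Reagents that add atoms: iodomethane CI
Why: Williamson methylation of the chelated ring A C2 phenol should proceed in a polar solvent, and the diaryl ester should survive anhydrous carbonate because its carbonyl is shielded by two ortho substituents.

Step 14
Reactants: 21 benzyl 4-[4-(benzyloxy)-2-methoxy-6-pentylbenzoyloxy]-2-methoxy-6-pentylbenzoate
Product: 22 4-O-demethylplanaic acid
Conditions: H2 (1 atm), 10% Pd/C, EtOAc, rt
Reagents that add atoms: none
Why: Hydrogenolysis of the benzyl ester and the benzyl ether over palladium on carbon should release the carboxylic acid and the ring A C4 phenol without affecting the aryl ester or the aryl methyl ethers.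

**Compound list**

1 | olivetol (5-pentylbenzene-1,3-diol) | CCCCCc1cc(O)cc(O)c1 | starting material
2 | [(2,4-dihydroxy-6-pentylphenyl)methylidene]dimethylammonium chloride | CCCCCc1cc(O)cc(O)c1C=[N+](C)C.[Cl-] | intermediate
3 | 2,4-dihydroxy-6-pentylbenzaldehyde | CCCCCc1cc(O)cc(O)c1C=O | intermediate
4 | 4-(allyloxy)-2-hydroxy-6-pentylbenzaldehyde | CCCCCc1cc(OCC=C)cc(O)c1C=O | intermediate
5 | 4-(allyloxy)-2-methoxy-6-pentylbenzaldehyde | CCCCCc1cc(OCC=C)cc(OC)c1C=O | intermediate
6 | 4-(allyloxy)-2-methoxy-6-pentylbenzoic acid | CCCCCc1cc(OCC=C)cc(OC)c1C(=O)O | intermediate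
7 | benzyl 4-(allyloxy)-2-methoxy-6-pentylbenzoate | CCCCCc1cc(OCC=C)cc(OC)c1C(=O)OCc1ccccc1 | intermediate
8 | benzyl 4-hydroxy-2-methoxy-6-pentylbenzoate | CCCCCc1cc(O)cc(OC)c1C(=O)OCc1ccccc1 | intermediate
9 | 2,2,6-trimethyl-4H-1,3-dioxin-4-one | CC1=CC(=O)OC(C)(C)O1 | starting material
10 | lithium 2,2-dimethyl-6-methylidene-6H-1,3-dioxin-4-olate (dienolate of 9) | [Li+].C=C1C=C([O-])OC(C)(C)O1 | intermediate
11 | 2,2-dimethyl-6-(2-oxopropyl)-4H-1,3-dioxin-4-one | CC(=O)CC1=CC(=O)OC(C)(C)O1 | intermediate
12 | hexanoyl chloride | CCCCCC(=O)Cl | starting material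
13 | N-methoxy-N-methylhexanamide | CCCCCC(=O)N(C)OC | intermediate
14 | dilithium dienediolate of 11 (deprotonated at the ring-bound CH2 and at the terminal CH3) | [Li+].[Li+].C=C([O-])C=C1C=C([O-])OC(C)(C)O1 | intermediate
15 | 6-(2,4-dioxononyl)-2,2-dimethyl-4H-1,3-dioxin-4-one | CCCCCC(=O)CC(=O)CC1=CC(=O)OC(C)(C)O1 | intermediate
16 | 3,5,7-trioxododec-1-en-1-one (acylketene) | CCCCCC(=O)CC(=O)CC(=O)C=C=O | intermediate
17 | benzyl 2-methoxy-6-pentyl-4-(3,5,7-trioxododecanoyloxy)benzoate | CCCCCC(=O)CC(=O)CC(=O)CC(=O)Oc1cc(CCCCC)c(C(=O)OCc2ccccc2)c(OC)c1 | intermediate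
18 | benzyl 4-[(2,6-dihydroxy-4-oxo-6-pentylcyclohex-1-ene-1-carbonyl)oxy]-2-methoxy-6-pentylbenzoate (racemic) | CCCCCC1(O)CC(=O)CC(O)=C1C(=O)Oc1cc(CCCCC)c(C(=O)OCc2ccccc2)c(OC)c1 | intermediate
19 | benzyl 4-(2,4-dihydroxy-6-pentylbenzoyloxy)-2-methoxy-6-pentylbenzoate | CCCCCc1cc(OC(=O)c2c(CCCCC)cc(O)cc2O)cc(OC)c1C(=O)OCc1ccccc1 | intermediate
20 | benzyl 4-[4-(benzyloxy)-2-hydroxy-6-pentylbenzoyloxy]-2-methoxy-6-pentylbenzoate | CCCCCc1cc(OC(=O)c2c(CCCCC)cc(OCc3ccccc3)cc2O)cc(OC)c1C(=O)OCc1ccccc1 | intermediate
21 | benzyl 4-[4-(benzyloxy)-2-methoxy-6-pentylbenzoyloxy]-2-methoxy-6-pentylbenzoate | CCCCCc1cc(OC(=O)c2c(CCCCC)cc(OCc3ccccc3)cc2OC)cc(OC)c1C(=O)OCc1ccccc1 | intermediate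
22 | 4-O-demethylplanaic acid, 4-(4-hydroxy-2-methoxy-6-pentylbenzoyloxy)-2-methoxy-6-pentylbenzoic acid | CCCCCc1cc(OC(=O)c2c(CCCCC)cc(O)cc2OC)cc(OC)c1C(=O)O | target

**Step count**

Total: 14 steps. Longest linear sequence: 11 steps (steps 1–6, then 10–14). The dioxinone branch (steps 7 and 9) and the Weinreb amide (step 8) are convergent side branches.

**Steps most likely to fail**

1. Step 11. The aryl ester is an activated acyl donor, so Claisen attack of C6 on C1, or lactonization of the C5 enol oxygen onto C1, may expel the ring B phenoxide before the aldol closure takes place. The fallback sets out from 15 (with 8) and comes back at 20. The same aldol aromatization would be run on the dioxinone itself, where C1 is locked in the cyclic acetal ester and nothing can leave: Et3N in CH2Cl2 followed by acid should close dioxinone C5 onto the terminal ketone of 15 to give 7-hydroxy-2,2-dimethyl-5-pentyl-4H-1,3-benzodioxin-4-one F1. Benzylation (BnBr, K2CO3, acetone) should give 7-(benzyloxy)-2,2-dimethyl-5-pentyl-4H-1,3-benzodioxin-4-one F2. Hydrolysis of the acetonide (KOH, DMSO/H2O, 80 °C; then HCl) should give 4-(benzyloxy)-2-hydroxy-6-pentylbenzoic acid F3. Carbodiimide esterification of this acid with phenol 8 (N,N'-dicyclohexylcarbodiimide, toluene, rt) would deliver 20.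

2. Step 10. The acylketene may be consumed by intramolecular O-acylation through its C5 enol (pyranone formation) or by dimerization faster than the weakly nucleophilic phenol can add. The fallback sets out from acid 6 and phenol 8 and comes back at 22. It is a classical depside esterification: (CF3CO)2O in toluene at rt turns 6 into its mixed anhydride, which should acylate 8 to give benzyl 4-[4-(allyloxy)-2-methoxy-6-pentylbenzoyloxy]-2-methoxy-6-pentylbenzoate F4. Deallylation (Pd(PPh3)4, morpholine, THF) should give benzyl 4-(4-hydroxy-2-methoxy-6-pentylbenzoyloxy)-2-methoxy-6-pentylbenzoate F5, and hydrogenolysis (H2, 10% Pd/C, EtOAc) would give 22.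

3. Step 9. Proton transfer between dianion 14 and the enolizable Weinreb amide, or sluggish acylation, may return 11 and leave the chain unextended. The fallback sets out from 11 and comes back at 15. The C–C bond would be formed by aldol addition instead of acylation: dianion 14 (LiN(iPr)2, THF, −78 °C) is added to hexanal (CCCCCC=O), a far better electrophile, to give racemic 6-(4-hydroxy-2-oxononyl)-2,2-dimethyl-4H-1,3-dioxin-4-one F6. Oxidation of the β-hydroxy ketone with Dess–Martin periodinane (CH2Cl2, rt) should then give 15.

**Further compounds**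

F1 | step 11 | 7-hydroxy-2,2-dimethyl-5-pentyl-4H-1,3-benzodioxin-4-one | CCCCCc1cc(O)cc2OC(C)(C)OC(=O)c12
F2 | step 11 | 7-(benzyloxy)-2,2-dimethyl-5-pentyl-4H-1,3-benzodioxin-4-one | CCCCCc1cc(OCc3ccccc3)cc2OC(C)(C)OC(=O)c12
F3 | step 11 | 4-(benzyloxy)-2-hydroxy-6-pentylbenzoic acid | CCCCCc1cc(OCc2ccccc2)cc(O)c1C(=O)O
F4 | step 10 | benzyl 4-[4-(allyloxy)-2-methoxy-6-pentylbenzoyloxy]-2-methoxy-6-pentylbenzoate | CCCCCc1cc(OC(=O)c2c(CCCCC)cc(OCC=C)cc2OC)cc(OC)c1C(=O)OCc1ccccc1
F5 | step 10 | benzyl 4-(4-hydroxy-2-methoxy-6-pentylbenzoyloxy)-2-methoxy-6-pentylbenzoate | CCCCCc1cc(OC(=O)c2c(CCCCC)cc(O)cc2OC)cc(OC)c1C(=O)OCc1ccccc1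
F6 | step 9 | 6-(4-hydroxy-2-oxononyl)-2,2-dimethyl-4H-1,3-dioxin-4-one (racemic) | CCCCCC(O)CC(=O)CC1=CC(=O)OC(C)(C)O1
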